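## Structural features

The target 30 is built on one cyclopentane ring, numbered here C1 (CH2O–acyl), C2 (CH3), C3 (O–acyl), C4 (CH2) and C5 (CH(CH2OH)2), with four stereocentres in a row (C5, C1, C2, C3) and the absolute configuration 1S,2R,3R,5R. Every vicinal pair is trans, which puts the C2 methyl group and the C5 arm on one face and the oxygen-bearing substituents of C1 and C3 on the other. Both oxygens carry the same (3S,4E)-4-formyl-3-(2-oxoethyl)hex-4-enoyl chain, whose single stereocentre is flanked by an (E)-2-ethylidene aldehyde, a CH2CHO arm and the CH2CO2 link. The fragile parts are the four aldehydes (two enals that can isomerise or deconjugate, two enolisable ones, in 1,5-relationship), the two esters (a δ-hydroxyl group set free on either chain would lactonise and expel the core) and the free 1,3-diol, which can acetalise with the aldehydes. The real difficulty is therefore double: to place C5 correctly against C2 and C3 on a ring whose C4 offers no handle, and to carry four aldehydes and a diol through esterification to one mild unmasking. The key step exploits that C1 and C5, together with the first carbon of each arm, are the ring-fusion carbons (C7a, C4a) and C1/C4 of a cyclopenta[c]pyran: the 1-oxadiene O=CH–C1=C5 of a cyclopentenecarbaldehyde takes up a vinyl ether across O and C5, and the temporary dihydropyran is later opened to the C1 formyl group and the C5 CH2CHO arm. Since C1 then sits α to an aldehyde, its configuration is settled by equilibration to the all-trans isomer, so the cycloaddition has to control only C5.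

## Logic of the disconnections

30 ⇒ 29. The four formyl groups and the 1,3-diol are traced back to four dimethyl acetals and one isopropylidene ketal. No C–C bond is cut. The reason is that the aldehydes must appear last and that no hydroxyl group may ever stand δ to the ester carbonyls. The gain is a single closing operation. The demand is a hydrolysis mild enough for two esters and two enals.

29 ⇒ 17 + 28 (twice). The two ester C–O bonds are cut. The same acid serves both positions, so the synthesis becomes convergent and the side-chain stereocentre is made once. The forward step must acylate a primary and a hindered secondary hydroxyl group while the diol of the C5 arm stays masked, and the acid must carry no free carbonyl group.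

17 ⇒ 16 ⇒ 15 ⇒ 13 ⇒ 12 ⇒ 11. After two protecting-group retrons (silyl ether, ketal), the arm is dismantled: one C–O bond (hydroboration), two carbonyl reductions, and the C=CH2 bond that brings the last carbon. The reason is that CH(CH2OH)2 is a CH2CHO arm plus one carbon. The gain is that 11 holds only the carbons of the cycloadduct. The demand is that the one-carbon homologation touches only the CH2CHO arm (the branched C1 aldehyde has no second α-hydrogen) and that C1 is reduced before it can drift from the trans arrangement.

11 ⇒ 9. The two aldehyde carbons are rejoined through one oxygen as an enol ether and a mixed acetal. This turns a flexible dialdehyde into a bicycle in which C5 is defined. The demand on the forward step is clean hydrolysis and equilibration of C1, the only epimerisable centre, to the isomer trans to both neighbours.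

9 ⇒ 7 + 8. The C4a–C4 bond (C5–CH2 of the target) and the O2–C3 acetal bond are cut in a retro-[4+2] sense. The gain is two simple components and a ring-forming step that creates the C5 stereocentre. The demand is π-facial selectivity syn to the methyl group. For this reason 7 carries a tert-butyldiphenylsilyl ether rather than a smaller trialkylsilyl ether: it shields the face anti to the methyl group and, unlike a small silyl ether, survives the aqueous acid that later opens the pyran. The (4R,5R) configuration of 7 and the (3S,4aS,6R,7R) configuration of 9 map without change onto C2, C3 and C5 of 30.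

7 ⇒ 6 ⇒ 4 ⇒ 3 ⇒ 1. The C–CHO bond is cut to an alkenyl triflate, this to the ketone, and the C3–O bond to the enone by conjugate borylation and oxidation. The gain is a four-step access from a commercial enone. The demands are an enantioselective β-borylation, a C2 centre that settles trans because it is epimerisable, and kinetic enolisation away from the β-silyloxy group.

28 ⇒ 27 ⇒ 26 ⇒ 24. Functional-group retrons lead from the acetal acid to a δ-lactone in which the carboxyl carbon and the future CH2CHO carbon are the two ends of the ring. The gain is that the stereocentre becomes C4 of a six-membered acceptor. The demand is that the opened hydroxy ester is oxidised before it can close again.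

24 ⇒ 22 + 23 and 22 ⇒ 20 ⇒ 19 ⇒ 18. The bond between the stereocentre and the alkenyl carbon is cut (asymmetric conjugate alkenylation), then the C–B bond to a C–I bond, the acetal to the aldehyde, and the C–I bond to an enal C–H bond. The gain is that the E-ethylidene aldehyde comes from a commercial enal with its geometry already thermodynamically fixed. The demand is retention of alkene geometry through metalation and transmetalation, and catalyst control of the new stereocentre.

## Other disconnections considered

Alternative 1: The C1–CH2 and C2–CH3 bonds are cut, leading back to the enantiopure cyclopentenone A2, (R)-4-(2,2-dimethyl-1,3-dioxan-5-yl)cyclopent-2-en-1-one, in which C3 is the carbonyl carbon and the diol arm is already in place. Forward, a CuI-catalysed (monovalent copper) addition of (isopropoxydimethylsilyl)methylmagnesium chloride to C1 anti to the C5 substituent, then methylation of the enolate at C2 with MeI anti to the new group, would give ketone A1. Reduction of the C3 ketone and Tamao oxidation of the C–Si bond would then reach 17 in two further steps.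
- In its favour: C1, C2 and C5 are set by substrate control from one stereocentre in the familiar trans,trans sense, C1 needs no equilibration, the hydroxymethyl group arrives at the right oxidation level, and the diol never has to be built on the ring. On these points and on the number of steps after the key step it is the better plan.
- Against it here: the magnesium enolate is a sluggish partner for MeI and may exchange protons first, so C4 methylation and over-methylation threaten. The C3 carbinol must come from hydride attack on the face of the methyl group, for which small hydrides have only a moderate inherent preference. A2 itself needs an asymmetric synthesis of several steps, which offsets the later saving.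
- Comparison: mechanistically it trades one catalyst-controlled cycloaddition for two ionic, substrate-controlled bond formations. The overall step count is judged about equal. The chosen plan is kept because its C3 oxygen is configurationally secure from step 1.

Alternative 2: The C1–C5 bond is cut to the acyclic enal A4, dimethyl 2-[(3R,4E)-3-(tert-butyldimethylsilyloxy)-4-methyl-6-oxohex-4-en-1-ylidene]propanedioate. Forward, a chiral imidazolidinone salt and a Hantzsch ester would transfer hydride to C2 of the iminium ion, and the resulting enamine would add to the alkylidene malonate (5-exo-trig Michael closure), forming C1–C5 and giving the all-trans aldehyde A3.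
- In its favour: the ring, three stereocentres and both arms are made in one organocatalytic step, and the malonate is a direct precursor of the 1,3-diol (one hydride reduction of A3 gives the triol that corresponds to 15). In bonds formed per step and in steps after the key step it is better than the chosen plan. In the control of C1, which is again α to an aldehyde and thermodynamically correctable, it is its equal.
- Against it here: the hydride transfer must set C2 next to an existing C3 silyloxy stereocentre on a β,β-disubstituted enal, and whether that pairing is matched is open. The γ-hydrogen at C3 invites dienamine formation, with loss of C3 integrity or of the silyloxy group. The closure must then set C5 as well. A4 also needs its own multistep asymmetric preparation.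
- Comparison: the chosen plan has C2 and C3 fixed and thermodynamically trans before the key step and asks the catalyst for one centre only.

Alternative 3: The C2–C3 bond is cut to the acyclic aldehyde A6, (3R,4R)-4-[(benzyloxy)methyl]-3-(2,2-dimethyl-1,3-dioxan-5-yl)hex-5-enal, in which C1 and C5 are already stereogenic and C2 is the inner carbon of a vinyl group. Forward, SmI2 (divalent samarium) with HMPA and tert-butanol would reduce the aldehyde to a ketyl that adds 5-exo-trig to the vinyl group. The primary radical is reduced and protonated to the C2 methyl group, giving cyclopentanol A5, from which hydrogenolysis of the benzyl ether leads to 17.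
- In its favour: the hydroxyl/methyl pair forms in the anti arrangement that ketyl–olefin closures prefer, the allylic C1 substituent should steer the methyl group trans, A5 arrives with its protecting groups already differentiated, and one step separates it from 17. On steps after the key step it is better than the chosen plan, and on C2/C3 relative control it is its equal.
- Against it here: ketyls of aldehydes add poorly to unactivated alkenes and are diverted to pinacol coupling or simple reduction. The reagent is stoichiometric and needs HMPA. A6, with its syn C1/C5 pair, has to be assembled acyclically in a long sequence.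
- Comparison: the cycloaddition of the chosen plan is catalytic, rests on a close precedent for the same heterodiene class, and starts from a four-step precursor.

Key step: step 5

Assumption: in steps 1, 5 and 15 the ligand antipode written is the one expected from the accepted stereochemical model of its catalyst family to give the configuration drawn; if the sense of induction were the reverse, the mirror-image ligand would be used and nothing else would change.

## Route

Step 1
Reactants: 1 2-methylcyclopent-2-en-1-one
Product: 3 (2S,3R)-3-hydroxy-2-methylcyclopentan-1-one, via β-boryl ketone 2 (not isolated)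
Conditions: CuCl (5 mol%), NaOtBu (10 mol%), (R)-1-[(S)-2-(diphenylphosphino)ferrocenyl]ethyldicyclohexylphosphine (6 mol%), B2pin2 (1.1 equiv), MeOH (2 equiv), THF, 0 → 23 °C; then NaBO3·4H2O, THF/H2O, 23 °C
Reagents that add atoms: bis(pinacolato)diboron CC1(C)OB(OC1(C)C)B1OC(C)(C)C(C)(C)O1 (boron of 2); sodium perborate [Na+].[O-]OB=O (oxygen of 3)
Why: Copper–boryl conjugate addition to a cyclic enone (β-borylation) followed by perborate oxidation with retention; the chiral bisphosphine–copper boryl complex selects the enone face at C3, and protonation of the copper enolate by MeOH, together with the ready epimerisation of C2, should leave the methyl group trans to the new C–B and then C–O bond.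

Step 2
Reactants: 3 (2S,3R)-3-hydroxy-2-methylcyclopentan-1-one
Product: 4 (2S,3R)-3-[(tert-butyldiphenylsilyl)oxy]-2-methylcyclopentan-1-one
Conditions: tert-butyl(chloro)diphenylsilane (1.2 equiv), imidazole (2.5 equiv), DMF, 23 °C
Reagents that add atoms: tert-butyl(chloro)diphenylsilane CC(C)(C)[Si](Cl)(c1ccccc1)c1ccccc1
Why: Standard silylation of a secondary alcohol; the bulky, acid-stable tert-butyldiphenylsilyl ether is preferred to a smaller trialkylsilyl ether because it must survive the aqueous acid of step 6 and shield the face anti to the methyl group in step 5, and imidazole is too weak a base to trigger β-elimination.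

Step 3
Reactants: 4 (2S,3R)-3-[(tert-butyldiphenylsilyl)oxy]-2-methylcyclopentan-1-one
Product: 6 (4R,5S)-4-[(tert-butyldiphenylsilyl)oxy]-5-methylcyclopent-1-en-1-yl trifluoromethanesulfonate, via lithium enolate 5 (not isolated)
Conditions: LiN(iPr)2 (1.1 equiv), THF, −78 °C; then PhNTf2 (1.15 equiv), −78 → 0 °C; aq. NH4Cl
Reagents that add atoms: lithium diisopropylamide [Li+].CC(C)[N-]C(C)C (lithium of 5); N-phenylbis(trifluoromethanesulfonimide) O=S(=O)(N(c1ccccc1)S(=O)(=O)C(F)(F)F)C(F)(F)F
Why: Kinetic deprotonation by the hindered amide at the unsubstituted methylene (not at the methyl-bearing carbon, whose enolate would expel the β-silyloxy group) and O-triflation of the lithium enolate; no stereocentre is touched.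

Step 4
Reactants: 6 (4R,5S)-4-[(tert-butyldiphenylsilyl)oxy]-5-methylcyclopent-1-en-1-yl trifluoromethanesulfonate
Product: 7 (4R,5R)-4-[(tert-butyldiphenylsilyl)oxy]-5-methylcyclopent-1-ene-1-carbaldehyde
Conditions: Pd(PPh3)4 (5 mol%), LiCl (3 equiv), CO (1 atm), Bu3SnH (1.2 equiv, syringe pump), THF, 50 °C
Reagents that add atoms: carbon monoxide [C-]#[O+]
Why: Palladium-catalysed reductive carbonylation (formylation) of an alkenyl triflate: oxidative addition to zerovalent palladium, CO insertion and hydride transfer from the tin hydride to the acyl complex; slow addition of the hydride under CO suppresses direct reduction of the triflate.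

Step 5
Reactants: 7 (4R,5R)-4-[(tert-butyldiphenylsilyl)oxy]-5-methylcyclopent-1-ene-1-carbaldehyde; 8 ethyl vinyl ether
Product: 9 (3S,4aS,6R,7R)-6-[(tert-butyldiphenylsilyl)oxy]-3-ethoxy-7-methyl-3,4,4a,5,6,7-hexahydrocyclopenta[c]pyran
Conditions: CrCl(L) (5 mol%; L = dianion C27H29NO2 of the Schiff base from (1S,2R)-1-aminoindan-2-ol and 3-(1-adamantyl)-2-hydroxy-5-methylbenzaldehyde), 4 Å molecular sieves, 8 (10 equiv, no other solvent), 23 °C
Reagents that add atoms: none
Why: The chromium centre (trivalent) binds the aldehyde oxygen of 7, lowers the LUMO of the s-cis 1-oxadiene O=CH–C1=C2 and lets the electron-rich alkene of 8 add in a concerted, asynchronous inverse-electron-demand [4+2] cycloaddition in which the CH2 terminus of 8 bonds to the enal β-carbon (C4a of 9, C5 of the target) slightly ahead of the O–C3 bond. The closest known reaction type is the chromium Schiff-base-catalysed hetero-Diels–Alder reaction of alkyl-substituted cyclopent-1-enecarbaldehydes with ethyl vinyl ether. The dihydropyran is closed by the cycloaddition itself (six-membered ring, both σ bonds formed suprafacially on each partner), so there is no separate ring-closing event with its own selectivity. C4a is set by the catalyst, which leaves one face of the bound heterodiene open; the antipode is chosen so that this is the face syn to the C7 methyl group, and the bulky silyloxy group on the opposite face at C6 works in the same direction. C3 follows from the endo orientation of the ethoxy group under the coordinated heterodiene, which places it cis to the C4a–C5 bond; this centre is lost again in step 6. Regiochemistry is fixed by polarity (nucleophilic CH2 of 8 to the electrophilic β-carbon, oxygen to the alkoxy-bearing carbon). The selectivity the step needs is π-facial selectivity against the allylic methyl group; it is secured by catalyst control, for which this catalyst family has precedent with 5-methyl-substituted heterodienes, reinforced by the trans silyloxy group of 7, while molecular sieves and excess 8 keep the Lewis acid active and the rate acceptable.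

Step 6
Reactants: 9 (3S,4aS,6R,7R)-6-[(tert-butyldiphenylsilyl)oxy]-3-ethoxy-7-methyl-3,4,4a,5,6,7-hexahydrocyclopenta[c]pyran
Product: 11 (1S,2R,3R,5S)-3-[(tert-butyldiphenylsilyl)oxy]-2-methyl-5-(2-oxoethyl)cyclopentane-1-carbaldehyde, via C1-epimeric dialdehyde 10 (not isolated)
Conditions: 1 M aq. HCl/THF (1:4), 23 °C; extractive work-up; then DBU (0.1 equiv), CH2Cl2, 0 °C
Reagents that add atoms: water O
Why: Acid hydrolysis of the enol ether and the mixed acetal opens the dihydropyran to a 1,5-dialdehyde; protonation at C7a on the convex face should first give mainly the C1 epimer 10, and because C1 is now α to a formyl group, catalytic DBU equilibrates it to 11, with the formyl group trans to both the C2 methyl group and the C5 arm (thermodynamic control). C5 is α to neither carbonyl group and stays fixed.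

Step 7
Reactants: 11 (1S,2R,3R,5S)-3-[(tert-butyldiphenylsilyl)oxy]-2-methyl-5-(2-oxoethyl)cyclopentane-1-carbaldehyde
Product: 12 (1S,2R,3R,5R)-3-[(tert-butyldiphenylsilyl)oxy]-2-methyl-5-(3-oxoprop-1-en-2-yl)cyclopentane-1-carbaldehyde
Conditions: 37% aq. CH2O (1.2 equiv), pyrrolidine (10 mol%), propionic acid (10 mol%), iPrOH, 45 °C
Reagents that add atoms: formaldehyde C=O
Why: Amine-catalysed Mannich condensation with formaldehyde followed by elimination of the amine (α-methylenation of an aldehyde that has an α-CH2 group); the α-branched C1 aldehyde has no second α-hydrogen and cannot give an enal, so only the CH2CHO arm should be converted, and any enamine-mediated epimerisation at C1 returns the same trans isomer.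

Step 8
Reactants: 12 (1S,2R,3R,5R)-3-[(tert-butyldiphenylsilyl)oxy]-2-methyl-5-(3-oxoprop-1-en-2-yl)cyclopentane-1-carbaldehyde
Product: 13 2-[(1R,2S,3R,4R)-4-[(tert-butyldiphenylsilyl)oxy]-2-(hydroxymethyl)-3-methylcyclopentyl]prop-2-en-1-ol
Conditions: NaBH4 (2.5 equiv), CeCl3·7H2O (1.2 equiv), MeOH, −40 → 0 °C
Reagents that add atoms: none
Why: Luche reduction: the cerium-modified borohydride reduces the saturated aldehyde and, by 1,2-addition only, the enal; C1 becomes CH2OH and can no longer epimerise.

Step 9
Reactants: 13 2-[(1R,2S,3R,4R)-4-[(tert-butyldiphenylsilyl)oxy]-2-(hydroxymethyl)-3-methylcyclopentyl]prop-2-en-1-ol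
Product: 15 2-[(1R,2S,3R,4R)-4-[(tert-butyldiphenylsilyl)oxy]-2-(hydroxymethyl)-3-methylcyclopentyl]propane-1,3-diol, via tris-borane adduct 14 (not isolated)
Conditions: 9-BBN (0.5 M in THF, 3.5 equiv), THF, 0 → 23 °C; then 3 M aq. NaOH, 30% H2O2, 0 → 23 °C
Reagents that add atoms: 9-borabicyclo[3.3.1]nonane [H]B1C2CCCC1CCC2 (boron of 14); hydrogen peroxide OO (oxygen of 15)
Why: Anti-Markovnikov hydroboration of the 1,1-disubstituted alkene (the two hydroxyl groups are first converted into borinates with loss of H2) and oxidation with retention give the primary alcohol; the carbon that is stereogenic in 14 carries two identical CH2OH arms after oxidation, so its configuration is of no consequence.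

Step 10
Reactants: 15 2-[(1R,2S,3R,4R)-4-[(tert-butyldiphenylsilyl)oxy]-2-(hydroxymethyl)-3-methylcyclopentyl]propane-1,3-diol
Product: 16 [(1S,2R,3R,5R)-3-[(tert-butyldiphenylsilyl)oxy]-5-(2,2-dimethyl-1,3-dioxan-5-yl)-2-methylcyclopentyl]methanol
Conditions: 2,2-dimethoxypropane (1.5 equiv), PPTS (5 mol%), acetone, 23 °C; Et3N quench
Reagents that add atoms: 2,2-dimethoxypropane COC(C)(C)OC
Why: Acid-catalysed transketalisation under thermodynamic control: the six-membered 1,3-dioxane of the 1,3-diol is strongly preferred over an eight-membered ketal that would have to include the C1 hydroxymethyl group, which is therefore left free.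

Step 11
Reactants: 16 [(1S,2R,3R,5R)-3-[(tert-butyldiphenylsilyl)oxy]-5-(2,2-dimethyl-1,3-dioxan-5-yl)-2-methylcyclopentyl]methanol
Product: 17 (1R,2R,3S,4R)-4-(2,2-dimethyl-1,3-dioxan-5-yl)-3-(hydroxymethyl)-2-methylcyclopentan-1-ol
Conditions: Bu4NF (1 M in THF, 1.5 equiv), THF, 23 → 40 °C; aq. NH4Cl
Reagents that add atoms: none
Why: Fluoride-mediated cleavage of the silyl ether, driven by Si–F bond formation; the ketal and the primary alcohol are inert to the reagent.

Step 12
Reactants: 18 (E)-but-2-enal
Product: 19 (Z)-2-iodobut-2-enal
Conditions: I2 (1.5 equiv), K2CO3 (1.2 equiv), DMAP (0.2 equiv), THF/H2O (1:1), 23 °C, dark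
Reagents that add atoms: iodine II
Why: α-Iodination of an enal by conjugate addition of DMAP, iodination of the resulting enolate and elimination of the amine; the thermodynamically preferred isomer, with the formyl group trans to the methyl group, is the (Z)-iodide.

Step 13
Reactants: 19 (Z)-2-iodobut-2-enal
Product: 20 (Z)-2-iodo-1,1-dimethoxybut-2-ene
Conditions: HC(OMe)3 (2 equiv), p-TsOH·H2O (1 mol%), MeOH, 0 → 23 °C; NaHCO3
Reagents that add atoms: trimethyl orthoformate COC(OC)OC
Why: Acid-catalysed acetalisation with the orthoformate as water scavenger; masking the aldehyde allows halogen–lithium exchange and carries the future enal through to the last step, and the double-bond geometry is untouched.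

Step 14
Reactants: 20 (Z)-2-iodo-1,1-dimethoxybut-2-ene
Product: 22 2-[(E)-1,1-dimethoxybut-2-en-2-yl]-4,4,5,5-tetramethyl-1,3,2-dioxaborolane, via alkenyllithium 21 (not isolated)
Conditions: t-BuLi (2.05 equiv), Et2O, −78 °C; then 2-isopropoxy-4,4,5,5-tetramethyl-1,3,2-dioxaborolane (1.3 equiv), −78 → 0 °C; aq. NH4Cl
Reagents that add atoms: tert-butyllithium [Li]C(C)(C)C (lithium of 21); 2-isopropoxy-4,4,5,5-tetramethyl-1,3,2-dioxaborolane CC(C)OB1OC(C)(C)C(C)(C)O1
Why: Iodine–lithium exchange gives a configurationally stable alkenyllithium at −78 °C (α-lithiated enal acetals persist at this temperature), which is borylated with retention, so boron ends up cis to the methyl group as the later E-enal requires.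

Step 15
Reactants: 22 2-[(E)-1,1-dimethoxybut-2-en-2-yl]-4,4,5,5-tetramethyl-1,3,2-dioxaborolane; 23 5,6-dihydro-2H-pyran-2-one
Product: 24 (4S)-4-[(2E)-1,1-dimethoxybut-2-en-2-yl]oxan-2-one
Conditions: [RhCl(C2H4)2]2 (2.5 mol%), (S)-BINAP (5.5 mol%), KOH (10 mol%), 22 (1.5 equiv), 1,4-dioxane/H2O (10:1), 40 °C
Reagents that add atoms: none
Why: Rhodium-catalysed asymmetric conjugate addition of an alkenylboron reagent to an α,β-unsaturated lactone (Hayashi–Miyaura reaction): transmetalation to the hydroxorhodium–BINAP complex (monovalent rhodium), enantioface-selective insertion of the lactone C=C bond and hydrolysis of the rhodium enolate by water. The (S)-BINAP complex should expose the lactone face that gives the (4S) adduct, and the alkenyl group is transferred with retention of its geometry.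

Step 16
Reactants: 24 (4S)-4-[(2E)-1,1-dimethoxybut-2-en-2-yl]oxan-2-one
Product: 26 methyl (3S,4E)-4-(dimethoxymethyl)-3-(2-oxoethyl)hex-4-enoate, via hydroxy ester 25 (not isolated)
Conditions: Et3N (3 equiv), MeOH, 23 °C; evaporation below 25 °C; then 1,1,1-triacetoxy-1,1-dihydro-1,2-benziodoxol-3(1H)-one (1.3 equiv), NaHCO3, CH2Cl2, 0 → 23 °C
Reagents that add atoms: methanol CO
Why: Base-catalysed methanolysis opens the δ-lactone to the hydroxy ester, which is oxidised at once with the buffered periodinane because it would relactonise on storage; the stereocentre is β to both carbonyl groups and cannot epimerise.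

Step 17
Reactants: 26 methyl (3S,4E)-4-(dimethoxymethyl)-3-(2-oxoethyl)hex-4-enoate
Product: 27 methyl (3S,4E)-3-(2,2-dimethoxyethyl)-4-(dimethoxymethyl)hex-4-enoate
Conditions: HC(OMe)3 (3 equiv), PPTS (5 mol%), MeOH, 23 °C
Reagents that add atoms: trimethyl orthoformate COC(OC)OC
Why: Acetalisation of the aliphatic aldehyde, so that the acid can be liberated and coupled without the aldehyde–acid pair closing to a cyclic pseudo-acid.

Step 18
Reactants: 27 methyl (3S,4E)-3-(2,2-dimethoxyethyl)-4-(dimethoxymethyl)hex-4-enoate
Product: 28 (3S,4E)-3-(2,2-dimethoxyethyl)-4-(dimethoxymethyl)hex-4-enoic acid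
Conditions: LiOH·H2O (3 equiv), THF/MeOH/H2O (3:1:1), 0 → 23 °C; then 1 M HCl to pH 4 at 0 °C, EtOAc extraction
Reagents that add atoms: lithium hydroxide [Li+].[OH-]
Why: Saponification of the methyl ester; acetals are stable to hydroxide, and acidification only to pH 4 in the cold keeps them intact.

Step 19
Reactants: 17 (1R,2R,3S,4R)-4-(2,2-dimethyl-1,3-dioxan-5-yl)-3-(hydroxymethyl)-2-methylcyclopentan-1-ol; 28 (3S,4E)-3-(2,2-dimethoxyethyl)-4-(dimethoxymethyl)hex-4-enoic acid
Product: 29 {(1S,2R,3R,5R)-3-{[(3S,4E)-3-(2,2-dimethoxyethyl)-4-(dimethoxymethyl)hex-4-enoyl]oxy}-5-(2,2-dimethyl-1,3-dioxan-5-yl)-2-methylcyclopentyl}methyl (3S,4E)-3-(2,2-dimethoxyethyl)-4-(dimethoxymethyl)hex-4-enoate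
Conditions: 28 (2.6 equiv), DCC (3 equiv), DMAP (0.5 equiv), CH2Cl2, 0 → 23 °C
Reagents that add atoms: none
Why: Steglich esterification (carbodiimide activation, acyl transfer by DMAP) of both the primary and the secondary hydroxyl group with an excess of the acid; the acid has no α-stereocentre, so activation cannot epimerise it, and all aldehyde equivalents are inert acetals.

Step 20
Reactants: 29 the fully protected diester
Product: 30 [(1S,2R,3R,5R)-5-(1,3-dihydroxypropan-2-yl)-3-{[(3S,4E)-4-formyl-3-(2-oxoethyl)hex-4-enoyl]oxy}-2-methylcyclopentyl]methyl (3S,4E)-4-formyl-3-(2-oxoethyl)hex-4-enoate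
Conditions: THF/1 M aq. HCl (3:1), 0 → 23 °C; NaHCO3 to pH 6, EtOAc extraction
Reagents that add atoms: water O
Why: Specific-acid-catalysed hydrolysis of four dimethyl acetals and the isopropylidene ketal in one operation; esters are stable at this acidity, the E enals are the thermodynamic isomers and no stereocentre is α to a carbonyl group, so nothing can epimerise.

## Compound list

1 | 2-methylcyclopent-2-en-1-one | CC1=CCCC1=O | starting material
2 | (2S,3R)-2-methyl-3-(4,4,5,5-tetramethyl-1,3,2-dioxaborolan-2-yl)cyclopentan-1-one | O=C1CC[C@@H](B2OC(C)(C)C(C)(C)O2)[C@@H]1C | intermediate (not isolated)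
3 | (2S,3R)-3-hydroxy-2-methylcyclopentan-1-one | O=C1CC[C@@H](O)[C@@H]1C | intermediate
4 | (2S,3R)-3-[(tert-butyldiphenylsilyl)oxy]-2-methylcyclopentan-1-one | O=C1CC[C@@H](O[Si](c2ccccc2)(c2ccccc2)C(C)(C)C)[C@@H]1C | intermediate
5 | lithium (4R,5S)-4-[(tert-butyldiphenylsilyl)oxy]-5-methylcyclopent-1-en-1-olate | [Li+].[O-]C1=CC[C@@H](O[Si](c2ccccc2)(c2ccccc2)C(C)(C)C)[C@@H]1C | intermediate (not isolated)
6 | (4R,5S)-4-[(tert-butyldiphenylsilyl)oxy]-5-methylcyclopent-1-en-1-yl trifluoromethanesulfonate | FC(F)(F)S(=O)(=O)OC1=CC[C@@H](O[Si](c2ccccc2)(c2ccccc2)C(C)(C)C)[C@@H]1C | intermediate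
7 | (4R,5R)-4-[(tert-butyldiphenylsilyl)oxy]-5-methylcyclopent-1-ene-1-carbaldehyde | O=CC1=CC[C@@H](O[Si](c2ccccc2)(c2ccccc2)C(C)(C)C)[C@@H]1C | intermediate
8 | ethyl vinyl ether (ethoxyethene) | C=COCC | starting material
9 | (3S,4aS,6R,7R)-6-[(tert-butyldiphenylsilyl)oxy]-3-ethoxy-7-methyl-3,4,4a,5,6,7-hexahydrocyclopenta[c]pyran | O1C=C2[C@@H](C)[C@H](O[Si](c3ccccc3)(c3ccccc3)C(C)(C)C)C[C@H]2C[C@H]1OCC | intermediate
10 | (1R,2R,3R,5S)-3-[(tert-butyldiphenylsilyl)oxy]-2-methyl-5-(2-oxoethyl)cyclopentane-1-carbaldehyde (C1 epimer of 11) | O=C[C@H]1[C@@H](C)[C@H](O[Si](c2ccccc2)(c2ccccc2)C(C)(C)C)C[C@H]1CC=O | intermediate (not isolated)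
11 | (1S,2R,3R,5S)-3-[(tert-butyldiphenylsilyl)oxy]-2-methyl-5-(2-oxoethyl)cyclopentane-1-carbaldehyde | O=C[C@@H]1[C@@H](C)[C@H](O[Si](c2ccccc2)(c2ccccc2)C(C)(C)C)C[C@H]1CC=O | intermediate
12 | (1S,2R,3R,5R)-3-[(tert-butyldiphenylsilyl)oxy]-2-methyl-5-(3-oxoprop-1-en-2-yl)cyclopentane-1-carbaldehyde | O=C[C@@H]1[C@@H](C)[C@H](O[Si](c2ccccc2)(c2ccccc2)C(C)(C)C)C[C@H]1C(=C)C=O | intermediate
13 | 2-[(1R,2S,3R,4R)-4-[(tert-butyldiphenylsilyl)oxy]-2-(hydroxymethyl)-3-methylcyclopentyl]prop-2-en-1-ol | OC[C@@H]1[C@@H](C)[C@H](O[Si](c2ccccc2)(c2ccccc2)C(C)(C)C)C[C@H]1C(=C)CO | intermediate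
14 | tris(9-borabicyclo[3.3.1]nonan-9-yl) adduct of 13: 9-BBN borinates of both hydroxyl groups and B-alkyl-9-BBN at the former methylene carbon (epimers at the new CH) | B1(OC[C@@H]3[C@@H](C)[C@H](O[Si](c4ccccc4)(c4ccccc4)C(C)(C)C)C[C@H]3C(COB5C6CCCC5CCC6)CB7C8CCCC7CCC8)C2CCCC1CCC2 | intermediate (not isolated)
15 | 2-[(1R,2S,3R,4R)-4-[(tert-butyldiphenylsilyl)oxy]-2-(hydroxymethyl)-3-methylcyclopentyl]propane-1,3-diol | OC[C@@H]1[C@@H](C)[C@H](O[Si](c2ccccc2)(c2ccccc2)C(C)(C)C)C[C@H]1C(CO)CO | intermediate
16 | [(1S,2R,3R,5R)-3-[(tert-butyldiphenylsilyl)oxy]-5-(2,2-dimethyl-1,3-dioxan-5-yl)-2-methylcyclopentyl]methanol | OC[C@@H]1[C@@H](C)[C@H](O[Si](c2ccccc2)(c2ccccc2)C(C)(C)C)C[C@H]1C3COC(C)(C)OC3 | intermediate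
17 | (1R,2R,3S,4R)-4-(2,2-dimethyl-1,3-dioxan-5-yl)-3-(hydroxymethyl)-2-methylcyclopentan-1-ol | OC[C@@H]1[C@@H](C)[C@H](O)C[C@H]1C3COC(C)(C)OC3 | intermediate
18 | (E)-but-2-enal (crotonaldehyde) | C/C=C/C=O | starting material
19 | (Z)-2-iodobut-2-enal | C/C=C(/C=O)I | intermediate
20 | (Z)-2-iodo-1,1-dimethoxybut-2-ene | C/C=C(/C(OC)OC)I | intermediate
21 | [(E)-1,1-dimethoxybut-2-en-2-yl]lithium | C/C=C(/C(OC)OC)[Li] | intermediate (not isolated)
22 | 2-[(E)-1,1-dimethoxybut-2-en-2-yl]-4,4,5,5-tetramethyl-1,3,2-dioxaborolane | C/C=C(/C(OC)OC)B1OC(C)(C)C(C)(C)O1 | intermediate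
23 | 5,6-dihydro-2H-pyran-2-one | O=C1C=CCCO1 | starting material
24 | (4S)-4-[(2E)-1,1-dimethoxybut-2-en-2-yl]oxan-2-one | O=C1C[C@H](CCO1)/C(C(OC)OC)=C\C | intermediate
25 | methyl (3S,4E)-4-(dimethoxymethyl)-3-(2-hydroxyethyl)hex-4-enoate | COC(=O)C[C@H](CCO)/C(C(OC)OC)=C\C | intermediate (not isolated)
26 | methyl (3S,4E)-4-(dimethoxymethyl)-3-(2-oxoethyl)hex-4-enoate | COC(=O)C[C@H](CC=O)/C(C(OC)OC)=C\C | intermediate
27 | methyl (3S,4E)-3-(2,2-dimethoxyethyl)-4-(dimethoxymethyl)hex-4-enoate | COC(=O)C[C@H](CC(OC)OC)/C(C(OC)OC)=C\C | intermediate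
28 | (3S,4E)-3-(2,2-dimethoxyethyl)-4-(dimethoxymethyl)hex-4-enoic acid | OC(=O)C[C@H](CC(OC)OC)/C(C(OC)OC)=C\C | intermediate
29 | {(1S,2R,3R,5R)-3-{[(3S,4E)-3-(2,2-dimethoxyethyl)-4-(dimethoxymethyl)hex-4-enoyl]oxy}-5-(2,2-dimethyl-1,3-dioxan-5-yl)-2-methylcyclopentyl}methyl (3S,4E)-3-(2,2-dimethoxyethyl)-4-(dimethoxymethyl)hex-4-enoate | C/C=C(/C(OC)OC)[C@@H](CC(OC)OC)CC(=O)OC[C@@H]1[C@@H](C)[C@H](OC(=O)C[C@H](CC(OC)OC)/C(C(OC)OC)=C\C)C[C@H]1C2COC(C)(C)OC2 | intermediate
30 | [(1S,2R,3R,5R)-5-(1,3-dihydroxypropan-2-yl)-3-{[(3S,4E)-4-formyl-3-(2-oxoethyl)hex-4-enoyl]oxy}-2-methylcyclopentyl]methyl (3S,4E)-4-formyl-3-(2-oxoethyl)hex-4-enoate | C/C=C(/C=O)[C@@H](CC=O)CC(=O)OC[C@@H]1[C@@H](C)[C@H](OC(=O)C[C@H](CC=O)/C(C=O)=C\C)C[C@H]1C(CO)CO | target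

## Step count and least certain steps

Total step count: 20. Longest linear sequence: 13 steps (steps 1–11, 19 and 20). The side-chain branch (steps 12–18, seven steps) joins at step 19.

Step 5 (key step). The most likely failure is insufficient π-facial discrimination, because the catalyst has to deliver 8 to the face that carries the allylic methyl group. A second risk is slow conversion, with oligomerisation of 8 on the Lewis acid. Fallback, replacing the cycloaddition by a conjugate addition: from 7, iminium-catalysed Michael addition of dimethyl malonate (diarylprolinol silyl ether, the antipode that attacks the same face, then DBU equilibration of the formyl-bearing carbon) would give dimethyl 2-[(1R,2S,3R,4R)-4-[(tert-butyldiphenylsilyl)oxy]-2-formyl-3-methylcyclopentyl]propanedioate F1. LiAlH4 in THF would then reduce the aldehyde and both esters, and the route is rejoined at 15.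

Step 1. The α-methyl group on the enone may erode the enantioselectivity of the copper–boryl addition, and protonation may leave some cis isomer. Fallback, resolution in place of asymmetric catalysis: from 1, borylation–oxidation with CuCl, NaOtBu and an achiral bisphosphine would give racemic trans-3-hydroxy-2-methylcyclopentan-1-one F2. Candida antarctica lipase B with vinyl acetate should acylate the (3R) enantiomer faster (larger, branched C2 side against the C4 methylene), giving (1R,2S)-2-methyl-3-oxocyclopentyl acetate F3, which is separated from the unreacted enantiomer. Lipase-mediated hydrolysis of F3 at pH 7, which avoids β-elimination, returns the route at 3.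

Step 7. Formaldehyde may also react at the branched C1 aldehyde through its enamine (hydroxymethylation at a quaternary centre), and the 2-substituted acrolein may polymerise or drift into conjugation with the ring. Fallback, homologation at the lactone oxidation level: from 11, NaBH4 would give 2-[(1R,2S,3R,4R)-4-[(tert-butyldiphenylsilyl)oxy]-2-(hydroxymethyl)-3-methylcyclopentyl]ethan-1-ol F4. Oxidative lactonisation with TEMPO (cat.) and PhI(OAc)2, which should begin at the less hindered primary alcohol of the two-carbon arm, would give the trans-fused lactone (4aS,6R,7R,7aS)-6-[(tert-butyldiphenylsilyl)oxy]-7-methylhexahydrocyclopenta[c]pyran-3(1H)-one F5. Its lithium enolate (LiN(iPr)2, −78 °C) with monomeric formaldehyde would give the 4-(hydroxymethyl) lactone F6, whose new centre is irrelevant. LiAlH4 would then open it to 15.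

Step 15. Transmetalation of the α-branched, trisubstituted alkenylboronate to rhodium may be slow, so that protodeboronation and base-mediated opening of the lactone win. Fallback, auxiliary control in place of catalyst control: from 20, the alkenyllithium 21 is converted into the magnesium cuprate (MgBr2·OEt2, CuBr·SMe2) and added to (R)-3-[(E)-5,5-dimethoxypent-2-enoyl]-4-phenyloxazolidin-2-one F7, obtained by N-acylation of the commercial auxiliary. Addition anti to the phenyl group in the chelated s-cis conformer should give (R)-3-[(3S,4E)-3-(2,2-dimethoxyethyl)-4-(dimethoxymethyl)hex-4-enoyl]-4-phenyloxazolidin-2-one F8. LiOH/H2O2 would cleave the auxiliary and return the route at 28, bypassing steps 15–18.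

Step 20. During the acid treatment the liberated 1,3-diol may acetalise with the new aldehydes, or acetal cleavage may stay incomplete at an acidity that the esters still tolerate. Fallback, oxidative unmasking in which no aldehyde meets acid: from 17, Steglich esterification with 2-[(3aS,4E,5S,6aR)-4-ethylidene-2,2-dimethyltetrahydro-4H-cyclopenta[d][1,3]dioxol-5-yl]acetic acid F9 would give the bis-ester tris-acetonide F10. In F9 a cis-diol C–C bond holds the two future aldehyde carbons together; it needs its own preparation from a carbohydrate-derived isopropylidenedioxycyclopentenone by conjugate addition and Wittig ethylidenation. Aqueous acetic acid would remove all three ketals before any aldehyde exists, giving the hexaol F11. NaIO4 in aqueous THF at pH 7 would cleave only the two 1,2-diols, leave the 1,3-diol, and return the route at 30.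

Further compounds

F1 | step 5 | dimethyl 2-[(1R,2S,3R,4R)-4-[(tert-butyldiphenylsilyl)oxy]-2-formyl-3-methylcyclopentyl]propanedioate | O=C[C@@H]1[C@@H](C)[C@H](O[Si](c2ccccc2)(c2ccccc2)C(C)(C)C)C[C@H]1C(C(=O)OC)C(=O)OC
F2 | step 1 | racemic trans-3-hydroxy-2-methylcyclopentan-1-one (both enantiomers) | O=C1CC[C@@H](O)[C@@H]1C.O=C1CC[C@H](O)[C@H]1C
F3 | step 1 | (1R,2S)-2-methyl-3-oxocyclopentyl acetate | O=C1CC[C@@H](OC(C)=O)[C@@H]1C
F4 | step 7 | 2-[(1R,2S,3R,4R)-4-[(tert-butyldiphenylsilyl)oxy]-2-(hydroxymethyl)-3-methylcyclopentyl]ethan-1-ol | OC[C@@H]1[C@@H](C)[C@H](O[Si](c2ccccc2)(c2ccccc2)C(C)(C)C)C[C@H]1CCO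
F5 | step 7 | (4aS,6R,7R,7aS)-6-[(tert-butyldiphenylsilyl)oxy]-7-methylhexahydrocyclopenta[c]pyran-3(1H)-one | O=C1OC[C@@H]2[C@@H](C)[C@H](O[Si](c3ccccc3)(c3ccccc3)C(C)(C)C)C[C@H]2C1
F6 | step 7 | (4aR,6R,7R,7aS)-6-[(tert-butyldiphenylsilyl)oxy]-4-(hydroxymethyl)-7-methylhexahydrocyclopenta[c]pyran-3(1H)-one (C4 epimers) | O=C1OC[C@@H]2[C@@H](C)[C@H](O[Si](c3ccccc3)(c3ccccc3)C(C)(C)C)C[C@H]2C1CO
F7 | step 15 | (R)-3-[(E)-5,5-dimethoxypent-2-enoyl]-4-phenyloxazolidin-2-one | COC(OC)C/C=C/C(=O)N1[C@H](c2ccccc2)COC1=O
F8 | step 15 | (R)-3-[(3S,4E)-3-(2,2-dimethoxyethyl)-4-(dimethoxymethyl)hex-4-enoyl]-4-phenyloxazolidin-2-one | C/C=C(/C(OC)OC)[C@@H](CC(OC)OC)CC(=O)N1[C@H](c2ccccc2)COC1=O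
F9 | step 20 | 2-[(3aS,4E,5S,6aR)-4-ethylidene-2,2-dimethyltetrahydro-4H-cyclopenta[d][1,3]dioxol-5-yl]acetic acid | OC(=O)C[C@@H]1C[C@H]2OC(C)(C)O[C@H]2/C1=C/C
F10 | step 20 | bis-ester of 17 with F9 (both hydroxyl groups acylated; three isopropylidene ketals) | O=C(C[C@@H]2C[C@H]3OC(C)(C)O[C@H]3/C2=C/C)OC[C@@H]1[C@@H](C)[C@H](OC(=O)C[C@@H]2C[C@H]3OC(C)(C)O[C@H]3/C2=C/C)C[C@H]1C4COC(C)(C)OC4
F11 | step 20 | hexaol from F10 (two ring cis-1,2-diols and the free 1,3-diol) | O=C(C[C@@H]2C[C@@H](O)[C@@H](O)/C2=C/C)OC[C@@H]1[C@@H](C)[C@H](OC(=O)C[C@@H]2C[C@@H](O)[C@@H](O)/C2=C/C)C[C@H]1C(CO)CO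
A1 | alternative 1 | (2R,3S,4S)-4-(2,2-dimethyl-1,3-dioxan-5-yl)-3-{[dimethyl(propan-2-yloxy)silyl]methyl}-2-methylcyclopentan-1-one | CC(C)O[Si](C)(C)C[C@@H]1[C@@H](C)C(=O)C[C@H]1C2COC(C)(C)OC2
A2 | alternative 1 | (R)-4-(2,2-dimethyl-1,3-dioxan-5-yl)cyclopent-2-en-1-one | O=C1C[C@H](C=C1)C2COC(C)(C)OC2
A3 | alternative 2 | dimethyl 2-[(1R,2S,3R,4R)-4-(tert-butyldimethylsilyloxy)-2-formyl-3-methylcyclopentyl]propanedioate | O=C[C@@H]1[C@@H](C)[C@H](O[Si](C)(C)C(C)(C)C)C[C@H]1C(C(=O)OC)C(=O)OC
A4 | alternative 2 | dimethyl 2-[(3R,4E)-3-(tert-butyldimethylsilyloxy)-4-methyl-6-oxohex-4-en-1-ylidene]propanedioate | O=C/C=C(\C)[C@H](O[Si](C)(C)C(C)(C)C)CC=C(C(=O)OC)C(=O)OC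
A5 | alternative 3 | (1R,2R,3S,4R)-3-[(benzyloxy)methyl]-4-(2,2-dimethyl-1,3-dioxan-5-yl)-2-methylcyclopentan-1-ol | c1ccccc1COC[C@@H]2[C@@H](C)[C@H](O)C[C@H]2C3COC(C)(C)OC3
A6 | alternative 3 | (3R,4R)-4-[(benzyloxy)methyl]-3-(2,2-dimethyl-1,3-dioxan-5-yl)hex-5-enal | c1ccccc1COC[C@H](C=C)[C@@H](CC=O)C3COC(C)(C)OC3
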